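Count the electrophile's half-lives instead of its percentages, for then "half reacted" is exactly one half-life.

| setting | north-west | south-west | flask |
|---|---|---|---|
| electrophile | 0.063 M | 0.063 M | 0.063 M |
| nucleophile | 0.38 M | 0.59 M |  |
| remark | run made earlier | run made earlier |  |
| time |  |  | 8.0 h |

Both earlier runs charge the nucleophile at no less than 6.03 times the electrophile, so I expect pseudo-first-order decay, with a count that grows evenly with time and in proportion to the charge.

| run | time / h | target / % | electrophile / % |
|---|---|---|---|
| north-west | 1.00 | 33 | 69 |
| north-west | 2.50 | 46 | 56 |
| north-west | 3.00 | 42 | 53 |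
| north-west | 5.00 | 51 | 52 |
| north-west | 6.00 | 52 | 47 |
| north-west | 8.00 | 53 | 46 |
| south-west | 1.00 | 39 | 59 |
| south-west | 2.50 | 46 | 48 |
| south-west | 3.00 | 53 | 50 |
| south-west | 5.00 | 56 | 45 |
| south-west | 6.00 | 55 | 43 |
| south-west | 8.00 | 60 | 40 |

(readings scatter by 1.5 percentage points)

- the amount of nucleophile is what is sought; it is there from the start
- a reading or a percentage of target counts all its forms, free or not

But the north-west run counts 0.535 half-lives in its first 1.00 h and 1.12 by 8.00 h, so the count slows. The south-west run reads 1.32 at 8.00 h, a rise by a factor 1.18, less than the factor 1.55 in the charge. So I work with differences: the two runs read 0.318 half-lives gained at 8.0 h per doubling of the nucleophile charge, the doubling gain.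

- the concentration of nucleophile at which the part of the electrophile that has reacted at 8.0 h is just 50%, in M

The answer needs a count of one, 0.120 below the north-west run, and the doubling gain turns that into a charge of 0.292 M, as a reading with its scatter. The forecast stands higher than my figure at 0.31 M, on a ratio that “rises only as roughly the square root of free nucleophile”.

The flask gives 0.268 M.

    electrophile + nucleophile → acid set free + target (k = 2.91 L mol⁻¹ h⁻¹)
    nucleophile + acid set free ⇌ protonated nucleophile, settled at all times (K = 280 L mol⁻¹)
    electrophile → decomposition product (k = 3.73 × 10⁻⁴ h⁻¹)
    2 nucleophile → homo dimer (k = 5.42 L mol⁻¹ h⁻¹)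
    nucleophile + target ⇌ idle adduct, settled at all times (K = 29.1 L mol⁻¹)

In this flask the homo dimer step has half of its turnover up to 8.0 h behind it by 0.236 h, earlier than the target step at 0.771 h. At 8.00 h it uses nucleophile at 0.96 of the rate of the target step. This flask stands at one half-life at 8.0 h, so taking off the doubling gain of 0.318 for half its nucleophile leaves 0.682 half-lives, or 37.7% reacted, and the run with half the nucleophile gives 39.4%.

The readings come from a simulation on assumed constants; noise was put on by code.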